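Ring A is made last. Its four contiguous oxygen-bearing carbons C5, C6, C7 and C8 are mapped onto the four carbons of dimethyl squarate, and C4a and C8a onto the C5=C6 double bond of a 2-aryl-4H-pyran-4-one that already holds rings B and C. The precursor of the key step is a 4-hydroxycyclobutenone carrying this pyranone at its carbinol carbon. On heating, a Moore-type ring expansion should form the C4a–C5 bond and deliver ring A fully oxygenated as a 5,8-dihydroxy-6,7-dimethoxy unit in one operation. The 5-OH is then chelated to the C4 carbonyl, so only the 8-OH is methylated before debenzylation.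

Key step: step 6

Assumption: 1-(2-hydroxy-3,4,5,6-tetramethoxyphenyl)ethan-1-one, needed only in a fallback, is taken as purchasable. Ar = 3-(benzyloxy)-4,5-dimethoxyphenyl and TMP = 2,2,6,6-tetramethylpiperidin-1-yl throughout.

Step 1
Reactants: 1 3-hydroxy-4,5-dimethoxybenzoic acid
Product: 3 3-(benzyloxy)-4,5-dimethoxybenzoic acid, via benzyl ester 2 (not isolated)
Conditions: BnBr (2.3 equiv), K2CO3, DMF, 60 °C; then 2 M NaOH, MeOH, 60 °C; wash out neutrals; HCl to pH 2
Reagents that add atoms: benzyl bromide BrCc1ccccc1; sodium hydroxide [Na+].[OH-]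
Why: Williamson O-benzylation of phenoxide and carboxylate, then in-flask saponification of the benzyl ester by acyl–oxygen cleavage, should leave only the base-stable aryl benzyl ether, and the acid is purified by acid–base extraction.

Step 2
Reactants: 3 3-(benzyloxy)-4,5-dimethoxybenzoic acid
Product: 4 3-(benzyloxy)-4,5-dimethoxybenzoyl chloride
Conditions: (COCl)2 (1.3 equiv), DMF (cat.), CH2Cl2, 0 °C to rt; evaporate, use crude
Reagents that add atoms: oxalyl chloride ClC(=O)C(=O)Cl
Why: Acid chloride formation through the Vilsmeier-type chloroiminium salt is neutral, gives only gaseous by-products and leaves the methyl and benzyl ethers untouched.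

Step 3
Reactants: 4 3-(benzyloxy)-4,5-dimethoxybenzoyl chloride; 5 (E)-4-methoxybut-3-en-2-one
Product: 6 (E)-1-[3-(benzyloxy)-4,5-dimethoxyphenyl]-5-methoxypent-4-ene-1,3-dione
Conditions: 5 (2.2 equiv), LiN(SiMe3)2 (2.2 equiv), THF, −78 °C; then 4 in THF, −78 °C; AcOH quench
Reagents that add atoms: none
Why: Kinetic deprotonation of the methyl group of 5 gives the cross-conjugated lithium enolate, which is C-acylated by the aroyl chloride (crossed Claisen-type acylation), while the second equivalent of enolate deprotonates the more acidic 1,3-diketone as it forms and so prevents double acylation.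

Step 4
Reactants: 6 (E)-1-[3-(benzyloxy)-4,5-dimethoxyphenyl]-5-methoxypent-4-ene-1,3-dione
Product: 7 2-[3-(benzyloxy)-4,5-dimethoxyphenyl]-4H-pyran-4-one
Conditions: CF3CO2H (cat.), toluene, rt
Reagents that add atoms: none
Why: The enol oxygen of the aryl ketone adds in conjugate fashion to the protonated β-methoxy enone and methanol is expelled (acid-catalysed addition–elimination), which closes ring C as the 4-pyranone under conditions too mild to cleave the benzyl ether; the E geometry is lost here.

Step 5
Reactants: 7 2-[3-(benzyloxy)-4,5-dimethoxyphenyl]-4H-pyran-4-one; 8 dimethyl squarate (3,4-dimethoxycyclobut-3-ene-1,2-dione)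
Product: 10 rac-4-(6-Ar-4-oxo-4H-pyran-2-yl)-4-hydroxy-2,3-dimethoxycyclobut-2-en-1-one, via pyranonylmagnesium chloride 9 (not isolated)
Conditions: TMPMgCl·LiCl (1.2 equiv), THF, −40 °C; then cannulate into 8 (1.3 equiv), THF, −78 °C; aq NH4Cl at −78 °C
Reagents that add atoms: none
Why: The hindered magnesium amide should remove the most acidic ring proton, C6–H next to the ring oxygen (the counterpart of the C2 metalation of chromones by hindered amide bases), and the alkenyl Grignard 9 then adds 1,2 to one of the two equivalent, strongly electrophilic squarate carbonyls (standard organometallic addition to dialkyl squarates), giving the quaternary carbinol as a racemate that is destroyed in step 6.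

Step 6
Reactants: 10 rac-4-(6-Ar-4-oxo-4H-pyran-2-yl)-4-hydroxy-2,3-dimethoxycyclobut-2-en-1-one
Product: 13 2-[3-(benzyloxy)-4,5-dimethoxyphenyl]-5,8-dihydroxy-6,7-dimethoxy-4H-chromen-4-one, via dienylketene 11 (not isolated), via cyclohexadienone 12 (not isolated)
Conditions: degassed toluene (0.02 M), 110 °C, Ar; aq Na2S2O4 wash, work-up under Ar
Reagents that add atoms: none
Why: Proposed new method: heating should cleave the cyclobutenone C1–C4 bond in a conrotatory 4π-electron electrocyclic opening, the donor hydroxyl turning outward so that the pyranonyl group lies cis to the ketene in 11; the ketene carbon then bonds to pyranone C5 in a disrotatory 6π-electron electrocyclization that forms the C4a–C5 bond and closes the six-membered ring A as dienone 12, whose 4a-H sits between two carbonyls and enolizes at once to the aromatic hydroquinone 13. The closest known reaction type is the Moore rearrangement of 4-alkenyl-, 4-aryl- and 4-heteroaryl-4-hydroxycyclobutenones from dialkyl squarates to annulated 2,3-dialkoxyhydroquinones; a 4-oxo-4H-pyran-2-yl group as the unsaturated partner is the untested element. The pyranone C5=C6 bond is a weakly aromatic enol-ether alkene whose C5 is its nucleophilic end, which matches the electrophilic ketene carbon, so closure should be no harder than onto furyl or thienyl groups. No stereocentre remains, since the carbinol centre of 10 becomes sp2 in 11 and the transient C4a centre of 12 is erased by tautomerization. The step needs outward rotation of the oxygen substituent, secured by the known torquoselectivity of donor groups at C4, and closure at C5 only, secured because C5 is the sole hydrogen-bearing carbon next to the attachment carbon C6; lactonization of 11 to a butenolide is held back by dilution in a non-polar solvent.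

Step 7
Reactants: 13 2-[3-(benzyloxy)-4,5-dimethoxyphenyl]-5,8-dihydroxy-6,7-dimethoxy-4H-chromen-4-one
Product: 14 2-[3-(benzyloxy)-4,5-dimethoxyphenyl]-5-hydroxy-6,7,8-trimethoxy-4H-chromen-4-one (3'-O-benzylgardenin C)
Conditions: Me2SO4 (1.05 equiv), K2CO3 (1.2 equiv), degassed acetone, 40 °C, Ar
Reagents that add atoms: dimethyl sulfate COS(=O)(=O)OC
Why: Williamson-type O-methylation under weak base should touch only the free 8-OH, because the 5-OH is hydrogen-bonded to the C4 carbonyl and is less acidic and less nucleophilic, as in the classical partial methylation of 5-hydroxyflavones.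

Step 8
Reactants: 14 2-[3-(benzyloxy)-4,5-dimethoxyphenyl]-5-hydroxy-6,7,8-trimethoxy-4H-chromen-4-one
Product: 15 gardenin C, 5-hydroxy-2-(3-hydroxy-4,5-dimethoxyphenyl)-6,7,8-trimethoxy-4H-chromen-4-one
Conditions: H2 (1 atm), 10% Pd/C, EtOAc–MeOH, rt, stopped after one equivalent of H2
Reagents that add atoms: none
Why: Catalytic hydrogenolysis of the aryl benzyl ether is much faster than reduction of the flavone C2=C3 bond or carbonyl under these mild conditions, and the methyl ethers and the chelated phenol are inert.

Compound list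
1 | 3-hydroxy-4,5-dimethoxybenzoic acid | COc1cc(C(=O)O)cc(O)c1OC | starting material
2 | benzyl 3-(benzyloxy)-4,5-dimethoxybenzoate | COc1cc(C(=O)OCc2ccccc2)cc(OCc2ccccc2)c1OC | intermediate
3 | 3-(benzyloxy)-4,5-dimethoxybenzoic acid | COc1cc(C(=O)O)cc(OCc2ccccc2)c1OC | intermediate
4 | 3-(benzyloxy)-4,5-dimethoxybenzoyl chloride | COc1cc(C(=O)Cl)cc(OCc2ccccc2)c1OC | intermediate
5 | (E)-4-methoxybut-3-en-2-one | CO/C=C/C(C)=O | starting material
6 | (E)-1-[3-(benzyloxy)-4,5-dimethoxyphenyl]-5-methoxypent-4-ene-1,3-dione | CO/C=C/C(=O)CC(=O)c1cc(OC)c(OC)c(OCc2ccccc2)c1 | intermediate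
7 | 2-[3-(benzyloxy)-4,5-dimethoxyphenyl]-4H-pyran-4-one | O=c1ccoc(-c2cc(OC)c(OC)c(OCc3ccccc3)c2)c1 | intermediate
8 | dimethyl squarate (3,4-dimethoxycyclobut-3-ene-1,2-dione) | COc1c(OC)c(=O)c1=O | starting material
9 | {6-[3-(benzyloxy)-4,5-dimethoxyphenyl]-4-oxo-4H-pyran-2-yl}magnesium chloride (LiCl complex) | O=c1cc([Mg]Cl)oc(-c2cc(OC)c(OC)c(OCc3ccccc3)c2)c1 | intermediate
10 | rac-4-{6-[3-(benzyloxy)-4,5-dimethoxyphenyl]-4-oxo-4H-pyran-2-yl}-4-hydroxy-2,3-dimethoxycyclobut-2-en-1-one (racemic, centre unspecified) | COC1=C(OC)C(O)(c2cc(=O)cc(-c3cc(OC)c(OC)c(OCc4ccccc4)c3)o2)C1=O | intermediate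
11 | (3Z)-4-{6-[3-(benzyloxy)-4,5-dimethoxyphenyl]-4-oxo-4H-pyran-2-yl}-4-hydroxy-2,3-dimethoxybuta-1,3-dien-1-one (dienylketene, pyranonyl cis to the ketene carbon) | O=C=C(OC)/C(OC)=C(/O)c1cc(=O)cc(-c2cc(OC)c(OC)c(OCc3ccccc3)c2)o1 | intermediate
12 | rac-2-[3-(benzyloxy)-4,5-dimethoxyphenyl]-8-hydroxy-6,7-dimethoxy-4aH-chromene-4,5-dione (racemic, centre unspecified) | O=C1C(OC)=C(OC)C(O)=C2OC(-c3cc(OC)c(OC)c(OCc4ccccc4)c3)=CC(=O)C12 | intermediate
13 | 2-[3-(benzyloxy)-4,5-dimethoxyphenyl]-5,8-dihydroxy-6,7-dimethoxy-4H-chromen-4-one | COc1cc(-c2cc(=O)c3c(O)c(OC)c(OC)c(O)c3o2)cc(OCc2ccccc2)c1OC | intermediate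
14 | 2-[3-(benzyloxy)-4,5-dimethoxyphenyl]-5-hydroxy-6,7,8-trimethoxy-4H-chromen-4-one | COc1cc(-c2cc(=O)c3c(O)c(OC)c(OC)c(OC)c3o2)cc(OCc2ccccc2)c1OC | intermediate
15 | gardenin C, 5-hydroxy-2-(3-hydroxy-4,5-dimethoxyphenyl)-6,7,8-trimethoxy-4H-chromen-4-one | COc1cc(-c2cc(=O)c3c(O)c(OC)c(OC)c(OC)c3o2)cc(O)c1OC | target

Total step count: 8. Longest linear sequence: 8 steps (1 to 15); 5 and 8 enter as purchased fragments. The target has no stereocentre, and the only centres on the route (in 10 and 12) are racemic and erased in step 6.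

Steps most likely to fail

Step 6. The ketene 11 may be captured by its own hydroxyl to give a butenolide, or the electron-poor pyranone double bond may close too slowly, so that decomposition or oxidation of the hydroquinone takes over. The fallback uses only known flavone chemistry, sets out from acid chloride 4 and comes back to the route at 15. Acid chloride 4 acylates the phenol of 1-(2-hydroxy-3,4,5,6-tetramethoxyphenyl)ethan-1-one F1 in pyridine to give 2-acetyl-3,4,5,6-tetramethoxyphenyl 3-(benzyloxy)-4,5-dimethoxybenzoate F2. Baker–Venkataraman rearrangement (KOH, pyridine, 50 °C) should give 1-[3-(benzyloxy)-4,5-dimethoxyphenyl]-3-(2-hydroxy-3,4,5,6-tetramethoxyphenyl)propane-1,3-dione F3. Acid-catalysed cyclodehydration (p-TsOH, toluene, reflux) closes ring C to 2-[3-(benzyloxy)-4,5-dimethoxyphenyl]-5,6,7,8-tetramethoxy-4H-chromen-4-one F4. BCl3 (CH2Cl2, −78 to 0 °C) then cleaves the chelation-activated 5-methyl ether together with the benzyl ether to give 15.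

Step 5. Deprotonation may occur at the wrong ring carbon, because a magnesium amide can be steered by the carbonyl toward C5 or C3. A metalated position next to the carbonyl may fragment by ring opening, and residual amide may attack the squarate. A C5-magnesiated isomer would not be harmful, since after addition and ring expansion it converges on the same hydroquinone 13 (ring A is symmetrical at that stage); C3 metalation, however, is a dead end. The fallback sets out from pyranone 7 and comes back to the route at 9. Lewis-acid-free zincation with TMPZnCl·LiCl in THF, the protocol that selects the carbon next to the ring oxygen in chromones and gives non-fragmenting organozincs, should give {6-[3-(benzyloxy)-4,5-dimethoxyphenyl]-4-oxo-4H-pyran-2-yl}zinc chloride F5. Iodine converts this into 2-[3-(benzyloxy)-4,5-dimethoxyphenyl]-6-iodo-4H-pyran-4-one F6, which is isolated. Iodine–magnesium exchange with iPrMgCl·LiCl (THF, −78 °C) then generates 9 free of amine and amide, and addition to 8 continues as in the route.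

Step 7. Alkylation may spill over to the chelated 5-OH, or the hydroquinone may be oxidized by air to the 5,8-quinone under base before it is methylated. The fallback sets out from 13 and comes back to the route at 15. Exhaustive methylation (excess Me2SO4, K2CO3, acetone, reflux) gives 2-[3-(benzyloxy)-4,5-dimethoxyphenyl]-5,6,7,8-tetramethoxy-4H-chromen-4-one F7, the same structure as F4. BCl3 (CH2Cl2, −78 to 0 °C) then removes the 5-methyl group through the boron chelate and the benzyl group in the same operation to give 15.

Further compounds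
F1 | step 6 | 1-(2-hydroxy-3,4,5,6-tetramethoxyphenyl)ethan-1-one | CC(=O)c1c(O)c(OC)c(OC)c(OC)c1OC
F2 | step 6 | 2-acetyl-3,4,5,6-tetramethoxyphenyl 3-(benzyloxy)-4,5-dimethoxybenzoate | CC(=O)c1c(OC(=O)c2cc(OC)c(OC)c(OCc3ccccc3)c2)c(OC)c(OC)c(OC)c1OC
F3 | step 6 | 1-[3-(benzyloxy)-4,5-dimethoxyphenyl]-3-(2-hydroxy-3,4,5,6-tetramethoxyphenyl)propane-1,3-dione | COc1cc(C(=O)CC(=O)c2c(O)c(OC)c(OC)c(OC)c2OC)cc(OCc2ccccc2)c1OC
F4 | step 6 | 2-[3-(benzyloxy)-4,5-dimethoxyphenyl]-5,6,7,8-tetramethoxy-4H-chromen-4-one | COc1cc(-c2cc(=O)c3c(OC)c(OC)c(OC)c(OC)c3o2)cc(OCc2ccccc2)c1OC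
F5 | step 5 | {6-[3-(benzyloxy)-4,5-dimethoxyphenyl]-4-oxo-4H-pyran-2-yl}zinc chloride | O=c1cc([Zn]Cl)oc(-c2cc(OC)c(OC)c(OCc3ccccc3)c2)c1
F6 | step 5 | 2-[3-(benzyloxy)-4,5-dimethoxyphenyl]-6-iodo-4H-pyran-4-one | O=c1cc(I)oc(-c2cc(OC)c(OC)c(OCc3ccccc3)c2)c1
F7 | step 7 | 2-[3-(benzyloxy)-4,5-dimethoxyphenyl]-5,6,7,8-tetramethoxy-4H-chromen-4-one | COc1cc(-c2cc(=O)c3c(OC)c(OC)c(OC)c(OC)c3o2)cc(OCc2ccccc2)c1OC
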